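Readings and results were computed from invented constants; scatter was added.

The target and its isomer are the two products read in this flask, and the questions concern the ratio c(isomer of the product)/c(target).

| setting | Friday's | Wednesday's | Monday's | flask |
|---|---|---|---|---|
| starting material | 10 mM | 15 mM | 20 mM | 20 mM |
| protic impurity | 6 mM | 6 mM | 3 mM | 6.00 mM |
| remark | run made earlier | run made earlier | run made earlier |  |
| time |  |  |  | 2.5 h |

- Friday's (time / min: isomer of the product / %, target / %): 20.0: 53.7, 20.2; 40.0: 54.1, 19.7; 60.0: 53.5, 19.9; 80.0: 53.4, 19.8; 90.0: 54.0, 20.6; 120: 53.6, 19.9
- Wednesday's (time / min: isomer of the product / %, target / %): 20.0: 55.6, 20.3; 40.0: 55.3, 19.6; 60.0: 54.8, 20.4; 80.0: 55.7, 20.7; 90.0: 54.7, 20.2; 120: 55.3, 20.3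
- Monday's (time / min: isomer of the product / %, target / %): 10.0: 62.4, 23.4; 30.0: 62.9, 23.9; 60.0: 63.0, 23.3; 80.0: 63.0, 23.2; 120: 62.8, 22.7

(each reading ± 0.3 percentage points)

- percentages count the starting material that a species holds: one side product counts as two
- what was read earlier has a scatter of 0.3 percentage points, one standard deviation
- steps thought possible: starting material + target -> side product; other conformer + protic impurity -> quenched substrate; target <-> isomer of the product; starting material <-> other conformer; starting material -> target; other conformer -> isomer of the product; starting material <-> dormant form

1. ratio of isomer of the product to target at 2.0 s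
2. ratio of isomer of the product to target at 2.0 min
3. ratio of isomer of the product to target at 2.5 h
4. which of isomer of the product and target there is more of at 2.5 h

Starting material may give target, and the other conformer may give isomer. The other conformer may also be quenched by protic impurity, and starting material may join target to form side product. Target and isomer may interconvert.

Two chemists read these runs differently. She holds kinetic control: the two routes lay down a frozen ratio. Her evidence is that nothing moves, since Monday's isomer reads 62.4 % at 10.0 min and 62.8 % at 120 min.

He holds thermodynamic control: target and isomer exchange until a fixed ratio stands. He pools each run. Friday's ratio reads 2.68, Wednesday's 2.73 and Monday's 2.70, though Monday's charge of starting material is twice Friday's and its protic impurity half Friday's. The side step consumes target and the quench drains the conformer route, he says, so a frozen ratio ought to climb from Friday to Monday.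

I side with him and carry one number: K, the ratio at which target and isomer stand in exchange, read as the mean of the three runs, 2.70. For the new flask I expect K at 2.5 h, so isomer holds 73.0 % of the pair and leads. The earliest reading is Monday's at 10.0 min, so 2.0 s and 2.0 min lie outside the runs, and I commit to nothing there.

The forecast, on his side, gives 1 at 2.0 s, 2.5 at 2.0 min and 2.7 at 2.5 h, with isomer of the product ahead, holding that “target and isomer are most likely equilibrated”.

The new flask gives 2.58 at 2.0 s, 2.71 at 2.0 min and 2.70 at 2.5 h, with isomer at 56.3 % and target at 20.8 % at that last time.

    starting material + target → side product (k = 0.390 M⁻¹ s⁻¹)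
    other conformer + protic impurity → quenched substrate (k = 1.80 M⁻¹ s⁻¹)
    target ⇌ isomer of the product (K = 2.70, k = 0.00260 s⁻¹)
    starting material ⇌ other conformer, settled at all times (K = 2.00)
    starting material → target (k = 0.0140 s⁻¹)
    other conformer → isomer of the product (k = 0.0180 s⁻¹)
    starting material ⇌ dormant form (K = 0.690, k = 0.140 s⁻¹)

The new flask's end ratio stands at K. The frozen view has its region in the new flask at times short against the relaxation half-life of the pair, 3.24 min by the exchange step alone with both directions counted: at 2.0 s that flask reads 2.58. The neighbour flask takes 80 mM of starting material, its other charges unchanged. K gives its end ratio as 2.70, so its target of 22.0 % calls for isomer at 59.4 %. The neighbour's ratio is 2.60 at 2.0 s and 3.10 at 2.0 min, then 2.70 at 2.5 h, with isomer at 59.3 %.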